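Compound numbers are those of the steps and of the compound list that follows them.

## Analysis of the target

Target 29 is an achiral, open-chain hexamer: six benzene rings (A to F) joined only through five diaryl ether oxygens, with fifteen free phenolic hydroxyls, no stereocentre and no carbon–carbon bond between rings. Ring A is a 2,4,6-trihydroxyphenyl end group. Rings B, D and E are 3,5-dihydroxy-1,4-phenylenedioxy units in which one ether oxygen lies between the two hydroxyls. Ring F is a 3,4,5-trihydroxyphenyl end group. Ring C is the exception: five neighbouring carbons carry oxygen (C1 the oxygen to ring B, C2 the oxygen to ring D, C3 to C5 hydroxyls) and only C6 carries hydrogen. The compound is an extremely electron-rich polyphenol, and rings C and F oxidise readily in air, above all under base, so the hydroxyls have to stay masked until the last step. The difficulty is regiochemical and steric, not stereochemical. A benzene with five contiguous oxygens in three different states cannot be built with confidence by aromatic substitution, and both ether bonds at ring C are congested (the ring B oxygen sits between two oxygenated carbons, and C2 of ring C sits between C1–O and C3–O). The route rests on reading C2, C3, C4 and C5 of ring C as the four oxygenated carbons of 11, and C1 plus C6 as a 1-(aryloxy)vinyl unit whose oxygen is already the ring B oxygen. Rings D, E and F repeat one substitution pattern and can be added one at a time from the single fluoroaldehyde 2.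

## Retrosynthetic reasoning

29 from 28. The fourteen O–methyl bonds of 28 are cut last. Methyl ethers are the only masking group that survives every earlier operation (carbonate base at 100 °C, peroxide, alkyllithium, thermolysis, fluoride). The forward step is an exhaustive Lewis-acid demethylation that must leave the five sp2–O–sp2 ether bonds untouched.

28 back to 18 through 26, 25, 23, 22 and 20. The aryl–oxygen bonds joining ring F to E, E to D and D to C are each cut at the carbon para to a formyl group. Rings D, E and F each carry the new oxygen para to the oxygen that continues the chain, with two methoxy groups beside the latter, which is exactly the pattern of 2. Each cycle is therefore a nucleophilic aromatic substitution of a phenoxide on 2 followed by conversion of the formyl group into the next phenol (20 to 22, 23 to 25, 26 to 28). The chain is grown from C towards F because in that direction the crowded oxygen (flanked by two methoxy groups) is always the nucleophile and the carbon attacked is unhindered.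

18 from 17. Ring C must offer its C2 oxygen as the nucleophile while its C5 oxygen stays capped. This asks for the two para oxygens to be differentiated, C2 as a silyl ether and C5 as a free phenol. Methylation of C5 then gives 18, whose silyl ether is opened by fluoride in the same flask in which the phenoxide 19 attacks 2.

17 from 14 (the strategic disconnection). The C5–C6 bond of ring C is cut and the C2–C5 bond is re-formed in thought, which folds the benzene ring back into the cyclobutenone 14. No other cut gives all five oxygens without an aromatic substitution. The forward reaction, through 15 and 16, has to open the four-membered ring, close the six-membered one and aromatise. It delivers the C2 oxygen silylated and the C5 oxygen free, which is exactly the differentiation needed above.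

14 from 13, and 13 from 10 and 11. The bond between C1 and C2 of ring C is cut. It forms by addition of a 1-(aryloxy)vinyl anion to one carbonyl group of 11, followed by silylation of the tertiary alcohol. Direct deprotonation of the corresponding aryl vinyl ether with a strong alkyllithium base was rejected. The substrate holds four arene C–H bonds that each lie between two ether oxygens (two on ring A, two on ring B), and such positions are metalated under milder conditions than the alpha position of a simple enol ether. The anion 12 is therefore generated by tin–lithium exchange from 10 at −78 °C, which is far faster than any C–H metalation.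

10 from 9, 9 from 7, 7 from 5 and 6. The carbon–tin bond comes from palladium-catalysed hydrostannation of the ethynyl ether 9. Compound 9 comes from 7 by double loss of chloride, and 7 comes from phenol 5 and trichloroethylene 6. The crowded oxygen of ring B is thus joined to the future C1 of ring C as a phenoxide adding to a two-carbon electrophile, before ring C exists. This avoids forming a tri-ortho-substituted diaryl ether by substitution. The price is two steps more than a direct O-vinylation and deprotonation would need.

5 from 3, and 3 from 1 and 2. The ring A–oxygen–ring B bond is cut para to the formyl group of 3. The first substitution–oxidation cycle, from purchased 1 and 2, gives the AB phenol 5, with the same two operations that later add rings D, E and F.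

## Alternatives that were turned down

Alternative 1: Here the hydroxyls para to the ether oxygen on ring A, at C4 of ring C and at C4 of ring F are traced back to formyl groups, and the same formyl groups would earlier activate the substitutions that join the rings. The forward key step is a threefold peracid oxidation of the hexameric trialdehyde A2, with aryl migration at each formyl group, and hydrolysis of the three formates to the triphenol A1.
- For it: each formyl group does double duty, the assembly is convergent, no organometallic reagent is needed, and every formyl group lies between two methoxy groups, so aryl migration is assured.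
- Against it: the formyl group on ring C is para to C1 but meta to C2. Ring C would therefore have to arrive as a fully substituted fluoro-hydroxy-benzaldehyde, and making that building block is the real problem, which this plan leaves open. In addition the carbons to be attacked on rings A and C carry ortho oxygen substituents (two on ring A), which hinder addition and put donor groups on the carbanionic positions of the intermediate.
- Comparison: on paper it is shorter and more convergent than the chosen route, and it is stronger in needing no tin and no alkyllithium. The chosen route offers in exchange a ring C whose five oxygens come from two purchased reagents with the C2/C5 differentiation built in, and it forms the crowded ring B–oxygen–C1 link outside the substitution manifold.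

Alternative 2: Ring A is taken apart into the aryloxymalonate A5 (the oxygen-bearing carbon and its two neighbours) and dimethyl 3-oxopentanedioate A4 (the other three ring carbons). The forward key step is a double Claisen condensation under a methoxide base, in which the two methylene carbons of A4 acylate the two ester groups of A5, to give the ring A diester A3. Saponification and double decarboxylation would follow.
- For it: the three ring A hydroxyls arrive free, so three fewer methyl ethers have to be cleaved, and the ring construction needs no transition metal.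
- Against it: it constructs the one ring that can simply be bought as 1, and says nothing about ring C, so a methylated BCDEF pentamer with the pentaoxygenated ring would still have to be made by another plan. The key step also falls at the very end, on the most valuable intermediate. Under base A5 is deprotonated at its central carbon, which deactivates its esters as acylating agents, while A4 condenses with itself.
- Comparison: it is weaker in step economy and in where the risk is placed. Its one advantage, fewer demethylations, is small, because eleven methyl ethers would remain.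

Alternative 3: The C1–oxygen bond of ring C and a C2–iodine bond are formed together across an aryne. Fluoride releases the aryne from the silyl triflate A7. The phenoxide of 5 adds at C1, away from the C3 methoxy group, and the C2 aryl anion is trapped by a perfluoroalkyl iodide to give the iodide A6.
- For it: it is convergent, ring C comes from a simple trioxygenated arene, addition to a 3-alkoxyaryne is reliably distal, and the crowded ring B–oxygen–C1 bond is made with a very reactive electrophile. All three methoxy groups are in place from the start. It is about as short as the chosen route and avoids tin and the cyclobutenone thermolysis, so on convergence and reagent toxicity it is the stronger plan.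
- Against it: the aryl anion must be iodinated faster than it is protonated, and the phenoxide may react at carbon as well as oxygen. The iodine then sits between an aryloxy and a methoxy group and still has to be exchanged for oxygen, by a hindered copper coupling or by hydroxylation, before the chain can grow. A7 itself needs several steps.
- Comparison: the chosen route offers in its place a C2 oxygen that is present from the start, masked and differentiated by the same event that builds the ring, so no carbon–halogen to carbon–oxygen exchange is needed at the most congested carbon.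

Key step: step 8

Remark: 1, 2, 6 and 11 are taken as purchasable; the carbinol carbon of 13 and 14 is a stereocentre, carried as the racemate, that disappears in step 8.

## Route

Step 1
Reactants: 1 2,4,6-trimethoxyphenol; 2 4-fluoro-2,6-dimethoxybenzaldehyde
Product: 3 AB aldehyde 2,6-dimethoxy-4-(2,4,6-trimethoxyphenoxy)benzaldehyde
Conditions: Cs2CO3, DMSO, 100 °C, argon
Reagents that add atoms: none
Why: Nucleophilic aromatic substitution (addition–elimination) of fluoride para to the formyl group; the two methoxy groups of 2 are meta to the carbon attacked and do not sit on the charge-bearing positions of the Meisenheimer intermediate.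

Step 2
Reactants: 3 AB aldehyde
Product: 5 AB phenol 2,6-dimethoxy-4-(2,4,6-trimethoxyphenoxy)phenol, via aryl formate 4 (not isolated)
Conditions: 30% aq H2O2, H2SO4 (cat.), MeOH–CH2Cl2, rt
Reagents that add atoms: hydrogen peroxide, OO
Why: Acid-catalysed Dakin oxidation (Baeyer–Villiger type); the aryl group, with two ortho methoxy groups and a para aryloxy group, migrates in preference to hydride, and methanol cleaves formate 4 to the phenol.

Step 3
Reactants: 5 AB phenol; 6 trichloroethylene
Product: 7 dichlorovinyl ether 2-{[(E)-1,2-dichloroethenyl]oxy}-1,3-dimethoxy-5-(2,4,6-trimethoxyphenoxy)benzene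
Conditions: K2CO3, DMF, 70 °C
Reagents that add atoms: none
Why: Base-mediated dehydrochlorination of 6 to dichloroacetylene and anti addition of the phenoxide across it, a standard entry to 1,2-dichlorovinyl ethers that tolerates hindered oxygen nucleophiles; the anti addition gives the E isomer.

Step 4
Reactants: 7 dichlorovinyl ether
Product: 9 ethynyl ether 2-(ethynyloxy)-1,3-dimethoxy-5-(2,4,6-trimethoxyphenoxy)benzene, via lithium acetylide 8 (not isolated)
Conditions: n-BuLi (2.3 equiv), Et2O, −78 to −40 °C; then H2O, −78 °C
Reagents that add atoms: none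
Why: Dehydrochlorination to the chloroalkynyl ether and chlorine–lithium exchange give acetylide 8, which is protonated on quench; n-BuLi at these temperatures does not metalate the arene C–H bonds.

Step 5
Reactants: 9 ethynyl ether
Product: 10 vinylstannane tributyl{1-[2,6-dimethoxy-4-(2,4,6-trimethoxyphenoxy)phenoxy]ethenyl}stannane
Conditions: Bu3SnH (slow addition), Pd(PPh3)4 (cat.), THF, 0 °C to rt
Reagents that add atoms: tributyltin hydride, CCCC[SnH](CCCC)CCCC
Why: Palladium-catalysed syn hydrostannation; with 1-alkynyl ethers and ynamides tin is delivered to the heteroatom-bearing carbon, which here should give the 1-(aryloxy)vinylstannane.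

Step 6
Reactants: 10 vinylstannane; 11 dimethyl squarate
Product: 13 carbinol racemic 4-{1-[2,6-dimethoxy-4-(2,4,6-trimethoxyphenoxy)phenoxy]ethenyl}-4-hydroxy-2,3-dimethoxycyclobut-2-en-1-one, via vinyllithium 12 (not isolated)
Conditions: n-BuLi, THF, −78 °C, 10 min; then 11, THF, −78 °C; aq NH4Cl, −78 °C
Reagents that add atoms: none
Why: Tin–lithium exchange at −78 °C is much faster than arene metalation and gives 12, which has no hydrogen ortho to the vinyloxy group on ring B; 12 adds 1,2 to one carbonyl group of 11 and the cold quench prevents a second addition. The new quaternary carbinol carbon forms as a racemate, which needs no control because it becomes an sp2 carbon in step 8.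

Step 7
Reactants: 13 carbinol
Product: 14 silyl ether racemic 4-(tert-butyldimethylsilyloxy)-4-{1-[2,6-dimethoxy-4-(2,4,6-trimethoxyphenoxy)phenoxy]ethenyl}-2,3-dimethoxycyclobut-2-en-1-one
Conditions: TBSOTf, 2,6-lutidine, CH2Cl2, −78 to 0 °C
Reagents that add atoms: tert-butyldimethylsilyl trifluoromethanesulfonate, CC(C)(C)[Si](C)(C)OS(=O)(=O)C(F)(F)F
Why: Silylation of a tertiary alcohol with a silyl triflate and a hindered base; the excess base keeps the acid-labile hydroxycyclobutenone from ionising or rearranging.

Step 8
Reactants: 14 silyl ether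
Product: 17 ABC phenol 4-(tert-butyldimethylsilyloxy)-5-[2,6-dimethoxy-4-(2,4,6-trimethoxyphenoxy)phenoxy]-2,3-dimethoxyphenol, via dienylketene 15 (not isolated), via cyclohexadienone 16 (not isolated)
Conditions: degassed toluene, 110 °C, argon
Reagents that add atoms: none
Why: Heating should open the cyclobutenone by conrotatory 4π cleavage of the bond between the carbonyl carbon and the silyloxy-bearing carbon to give dienylketene 15. The closest known reaction type is the thermal ring expansion of 4-alkenyl-4-hydroxy- or 4-silyloxycyclobutenones from squarate esters to hydroquinone derivatives (Moore rearrangement). Ring C then closes by a thermal disrotatory 6π electrocyclisation that joins the ketene carbon (C5) to the terminal methylene carbon (C6), and cyclohexadienone 16 tautomerises to the phenol with gain of aromaticity. No stereocentre is created and the one in 14 is destroyed. The selectivity needed is torquoselectivity: the vinyl group must rotate inward, toward the ketene. The strongly donating silyloxy group on the same carbon prefers outward rotation and thereby forces the vinyl group inward. The silyl group stays on the former carbinol oxygen (C2) and the ketene oxygen becomes the free C5 hydroxyl; the two are para, so no silyl transfer between them is possible. All five oxygens of ring C are thus in place with C2 and C5 differentiated.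

Step 9
Reactants: 17 ABC phenol
Product: 18 ABC silyl ether tert-butyl{6-[2,6-dimethoxy-4-(2,4,6-trimethoxyphenoxy)phenoxy]-2,3,4-trimethoxyphenoxy}dimethylsilane
Conditions: MeI, K2CO3, acetone, rt, argon
Reagents that add atoms: iodomethane, CI
Why: Williamson O-methylation of the unhindered C5 phenoxide; the aryl silyl ether at C2 lies between two ortho substituents and should survive carbonate in dry acetone.

Step 10
Reactants: 18 ABC silyl ether; 2 4-fluoro-2,6-dimethoxybenzaldehyde
Product: 20 ABCD aldehyde 4-{6-[2,6-dimethoxy-4-(2,4,6-trimethoxyphenoxy)phenoxy]-2,3,4-trimethoxyphenoxy}-2,6-dimethoxybenzaldehyde, via caesium phenoxide 19 (not isolated)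
Conditions: CsF, DMSO, 100 °C, argon
Reagents that add atoms: none
Why: Fluoride cleaves the aryl silyl ether to phenoxide 19, which displaces the para fluoride of 2 by nucleophilic aromatic substitution and releases fluoride again; the air-sensitive C2 phenol is never isolated.

Step 11
Reactants: 20 ABCD aldehyde
Product: 22 ABCD phenol 4-{6-[2,6-dimethoxy-4-(2,4,6-trimethoxyphenoxy)phenoxy]-2,3,4-trimethoxyphenoxy}-2,6-dimethoxyphenol, via aryl formate 21 (not isolated)
Conditions: 30% aq H2O2, H2SO4 (cat.), MeOH–CH2Cl2, rt
Reagents that add atoms: hydrogen peroxide, OO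
Why: Dakin oxidation as in step 2; the di-ortho-methoxy, para-aryloxy ring migrates and formate 21 is cleaved by methanol.

Step 12
Reactants: 22 ABCD phenol; 2 4-fluoro-2,6-dimethoxybenzaldehyde
Product: 23 ABCDE aldehyde 4-(4-{6-[2,6-dimethoxy-4-(2,4,6-trimethoxyphenoxy)phenoxy]-2,3,4-trimethoxyphenoxy}-2,6-dimethoxyphenoxy)-2,6-dimethoxybenzaldehyde
Conditions: Cs2CO3, DMSO, 110 °C, argon
Reagents that add atoms: none
Why: Nucleophilic aromatic substitution as in step 1, with the same type of 2,6-dimethoxyphenoxide nucleophile.

Step 13
Reactants: 23 ABCDE aldehyde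
Product: 25 ABCDE phenol 4-(4-{6-[2,6-dimethoxy-4-(2,4,6-trimethoxyphenoxy)phenoxy]-2,3,4-trimethoxyphenoxy}-2,6-dimethoxyphenoxy)-2,6-dimethoxyphenol, via aryl formate 24 (not isolated)
Conditions: 30% aq H2O2, H2SO4 (cat.), MeOH–CH2Cl2, rt
Reagents that add atoms: hydrogen peroxide, OO
Why: Dakin oxidation as in step 2.

Step 14
Reactants: 25 ABCDE phenol; 2 4-fluoro-2,6-dimethoxybenzaldehyde
Product: 26 ABCDEF aldehyde 4-[4-(4-{6-[2,6-dimethoxy-4-(2,4,6-trimethoxyphenoxy)phenoxy]-2,3,4-trimethoxyphenoxy}-2,6-dimethoxyphenoxy)-2,6-dimethoxyphenoxy]-2,6-dimethoxybenzaldehyde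
Conditions: Cs2CO3, DMSO, 110 °C, argon
Reagents that add atoms: none
Why: Nucleophilic aromatic substitution as in step 1.

Step 15
Reactants: 26 ABCDEF aldehyde
Product: 28 ABCDEF phenol 4-[4-(4-{6-[2,6-dimethoxy-4-(2,4,6-trimethoxyphenoxy)phenoxy]-2,3,4-trimethoxyphenoxy}-2,6-dimethoxyphenoxy)-2,6-dimethoxyphenoxy]-2,6-dimethoxyphenol, via aryl formate 27 (not isolated)
Conditions: 30% aq H2O2, H2SO4 (cat.), MeOH–CH2Cl2, rt
Reagents that add atoms: hydrogen peroxide, OO
Why: Dakin oxidation as in step 2; it turns the last formyl group into the 4-hydroxyl of ring F.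

Step 16
Reactants: 28 ABCDEF phenol
Product: 29 target 4-{3,5-dihydroxy-4-[3,5-dihydroxy-4-(3,4,5-trihydroxyphenoxy)phenoxy]phenoxy}-5-[2,6-dihydroxy-4-(2,4,6-trihydroxyphenoxy)phenoxy]benzene-1,2,3-triol
Conditions: BBr3 (excess), CH2Cl2, −78 °C to rt; then H2O, 0 °C, argon
Reagents that add atoms: none
Why: Lewis-acid cleavage of the fourteen aryl methyl ethers (boron coordination, then bromide attack at methyl); the diaryl ether bonds have no sp3 carbon for bromide to attack and should remain.

## Compound list

1 | 2,4,6-trimethoxyphenol | COc1cc(OC)c(O)c(OC)c1 | starting material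
2 | 4-fluoro-2,6-dimethoxybenzaldehyde | COc1cc(F)cc(OC)c1C=O | starting material
3 | 2,6-dimethoxy-4-(2,4,6-trimethoxyphenoxy)benzaldehyde | COc1cc(OC)c(Oc2cc(OC)c(C=O)c(OC)c2)c(OC)c1 | intermediate
4 | 2,6-dimethoxy-4-(2,4,6-trimethoxyphenoxy)phenyl formate | COc1cc(OC)c(Oc2cc(OC)c(OC=O)c(OC)c2)c(OC)c1 | intermediate
5 | 2,6-dimethoxy-4-(2,4,6-trimethoxyphenoxy)phenol | COc1cc(OC)c(Oc2cc(OC)c(O)c(OC)c2)c(OC)c1 | intermediate
6 | trichloroethylene (1,1,2-trichloroethene) | ClC=C(Cl)Cl | starting material
7 | 2-{[(E)-1,2-dichloroethenyl]oxy}-1,3-dimethoxy-5-(2,4,6-trimethoxyphenoxy)benzene | COc1cc(OC)c(Oc2cc(OC)c(O/C(Cl)=C\Cl)c(OC)c2)c(OC)c1 | intermediate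
8 | lithium [2,6-dimethoxy-4-(2,4,6-trimethoxyphenoxy)phenoxy]acetylide | COc1cc(OC)c(Oc2cc(OC)c(OC#C[Li])c(OC)c2)c(OC)c1 | intermediate
9 | 2-(ethynyloxy)-1,3-dimethoxy-5-(2,4,6-trimethoxyphenoxy)benzene | COc1cc(OC)c(Oc2cc(OC)c(OC#C)c(OC)c2)c(OC)c1 | intermediate
10 | tributyl{1-[2,6-dimethoxy-4-(2,4,6-trimethoxyphenoxy)phenoxy]ethenyl}stannane | COc1cc(OC)c(Oc2cc(OC)c(OC(=C)[Sn](CCCC)(CCCC)CCCC)c(OC)c2)c(OC)c1 | intermediate
11 | dimethyl squarate (3,4-dimethoxycyclobut-3-ene-1,2-dione) | COC1=C(OC)C(=O)C1=O | starting material
12 | {1-[2,6-dimethoxy-4-(2,4,6-trimethoxyphenoxy)phenoxy]ethenyl}lithium | COc1cc(OC)c(Oc2cc(OC)c(OC(=C)[Li])c(OC)c2)c(OC)c1 | intermediate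
13 | racemic 4-{1-[2,6-dimethoxy-4-(2,4,6-trimethoxyphenoxy)phenoxy]ethenyl}-4-hydroxy-2,3-dimethoxycyclobut-2-en-1-one | COc1cc(OC)c(Oc2cc(OC)c(OC(=C)C3(O)C(OC)=C(OC)C3=O)c(OC)c2)c(OC)c1 | intermediate
14 | racemic 4-(tert-butyldimethylsilyloxy)-4-{1-[2,6-dimethoxy-4-(2,4,6-trimethoxyphenoxy)phenoxy]ethenyl}-2,3-dimethoxycyclobut-2-en-1-one | COc1cc(OC)c(Oc2cc(OC)c(OC(=C)C3(O[Si](C)(C)C(C)(C)C)C(OC)=C(OC)C3=O)c(OC)c2)c(OC)c1 | intermediate
15 | (3Z)-4-(tert-butyldimethylsilyloxy)-5-[2,6-dimethoxy-4-(2,4,6-trimethoxyphenoxy)phenoxy]-2,3-dimethoxyhexa-1,3,5-trien-1-one | COc1cc(OC)c(Oc2cc(OC)c(OC(=C)/C(O[Si](C)(C)C(C)(C)C)=C(OC)\C(OC)=C=O)c(OC)c2)c(OC)c1 | intermediate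
16 | 4-(tert-butyldimethylsilyloxy)-5-[2,6-dimethoxy-4-(2,4,6-trimethoxyphenoxy)phenoxy]-2,3-dimethoxycyclohexa-2,4-dien-1-one | COc1cc(OC)c(Oc2cc(OC)c(OC3=C(O[Si](C)(C)C(C)(C)C)C(OC)=C(OC)C(=O)C3)c(OC)c2)c(OC)c1 | intermediate
17 | 4-(tert-butyldimethylsilyloxy)-5-[2,6-dimethoxy-4-(2,4,6-trimethoxyphenoxy)phenoxy]-2,3-dimethoxyphenol | COc1cc(OC)c(Oc2cc(OC)c(Oc3cc(O)c(OC)c(OC)c3O[Si](C)(C)C(C)(C)C)c(OC)c2)c(OC)c1 | intermediate
18 | tert-butyl{6-[2,6-dimethoxy-4-(2,4,6-trimethoxyphenoxy)phenoxy]-2,3,4-trimethoxyphenoxy}dimethylsilane | COc1cc(OC)c(Oc2cc(OC)c(Oc3cc(OC)c(OC)c(OC)c3O[Si](C)(C)C(C)(C)C)c(OC)c2)c(OC)c1 | intermediate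
19 | caesium 6-[2,6-dimethoxy-4-(2,4,6-trimethoxyphenoxy)phenoxy]-2,3,4-trimethoxyphenoxide | COc1cc(OC)c(Oc2cc(OC)c(Oc3cc(OC)c(OC)c(OC)c3[O-])c(OC)c2)c(OC)c1.[Cs+] | intermediate
20 | 4-{6-[2,6-dimethoxy-4-(2,4,6-trimethoxyphenoxy)phenoxy]-2,3,4-trimethoxyphenoxy}-2,6-dimethoxybenzaldehyde | COc1cc(OC)c(Oc2cc(OC)c(Oc3cc(OC)c(OC)c(OC)c3Oc3cc(OC)c(C=O)c(OC)c3)c(OC)c2)c(OC)c1 | intermediate
21 | 4-{6-[2,6-dimethoxy-4-(2,4,6-trimethoxyphenoxy)phenoxy]-2,3,4-trimethoxyphenoxy}-2,6-dimethoxyphenyl formate | COc1cc(OC)c(Oc2cc(OC)c(Oc3cc(OC)c(OC)c(OC)c3Oc3cc(OC)c(OC=O)c(OC)c3)c(OC)c2)c(OC)c1 | intermediate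
22 | 4-{6-[2,6-dimethoxy-4-(2,4,6-trimethoxyphenoxy)phenoxy]-2,3,4-trimethoxyphenoxy}-2,6-dimethoxyphenol | COc1cc(OC)c(Oc2cc(OC)c(Oc3cc(OC)c(OC)c(OC)c3Oc3cc(OC)c(O)c(OC)c3)c(OC)c2)c(OC)c1 | intermediate
23 | 4-(4-{6-[2,6-dimethoxy-4-(2,4,6-trimethoxyphenoxy)phenoxy]-2,3,4-trimethoxyphenoxy}-2,6-dimethoxyphenoxy)-2,6-dimethoxybenzaldehyde | COc1cc(OC)c(Oc2cc(OC)c(Oc3cc(OC)c(OC)c(OC)c3Oc3cc(OC)c(Oc4cc(OC)c(C=O)c(OC)c4)c(OC)c3)c(OC)c2)c(OC)c1 | intermediate
24 | 4-(4-{6-[2,6-dimethoxy-4-(2,4,6-trimethoxyphenoxy)phenoxy]-2,3,4-trimethoxyphenoxy}-2,6-dimethoxyphenoxy)-2,6-dimethoxyphenyl formate | COc1cc(OC)c(Oc2cc(OC)c(Oc3cc(OC)c(OC)c(OC)c3Oc3cc(OC)c(Oc4cc(OC)c(OC=O)c(OC)c4)c(OC)c3)c(OC)c2)c(OC)c1 | intermediate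
25 | 4-(4-{6-[2,6-dimethoxy-4-(2,4,6-trimethoxyphenoxy)phenoxy]-2,3,4-trimethoxyphenoxy}-2,6-dimethoxyphenoxy)-2,6-dimethoxyphenol | COc1cc(OC)c(Oc2cc(OC)c(Oc3cc(OC)c(OC)c(OC)c3Oc3cc(OC)c(Oc4cc(OC)c(O)c(OC)c4)c(OC)c3)c(OC)c2)c(OC)c1 | intermediate
26 | 4-[4-(4-{6-[2,6-dimethoxy-4-(2,4,6-trimethoxyphenoxy)phenoxy]-2,3,4-trimethoxyphenoxy}-2,6-dimethoxyphenoxy)-2,6-dimethoxyphenoxy]-2,6-dimethoxybenzaldehyde | COc1cc(OC)c(Oc2cc(OC)c(Oc3cc(OC)c(OC)c(OC)c3Oc3cc(OC)c(Oc4cc(OC)c(Oc5cc(OC)c(C=O)c(OC)c5)c(OC)c4)c(OC)c3)c(OC)c2)c(OC)c1 | intermediate
27 | 4-[4-(4-{6-[2,6-dimethoxy-4-(2,4,6-trimethoxyphenoxy)phenoxy]-2,3,4-trimethoxyphenoxy}-2,6-dimethoxyphenoxy)-2,6-dimethoxyphenoxy]-2,6-dimethoxyphenyl formate | COc1cc(OC)c(Oc2cc(OC)c(Oc3cc(OC)c(OC)c(OC)c3Oc3cc(OC)c(Oc4cc(OC)c(Oc5cc(OC)c(OC=O)c(OC)c5)c(OC)c4)c(OC)c3)c(OC)c2)c(OC)c1 | intermediate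
28 | 4-[4-(4-{6-[2,6-dimethoxy-4-(2,4,6-trimethoxyphenoxy)phenoxy]-2,3,4-trimethoxyphenoxy}-2,6-dimethoxyphenoxy)-2,6-dimethoxyphenoxy]-2,6-dimethoxyphenol | COc1cc(OC)c(Oc2cc(OC)c(Oc3cc(OC)c(OC)c(OC)c3Oc3cc(OC)c(Oc4cc(OC)c(Oc5cc(OC)c(O)c(OC)c5)c(OC)c4)c(OC)c3)c(OC)c2)c(OC)c1 | intermediate
29 | 4-{3,5-dihydroxy-4-[3,5-dihydroxy-4-(3,4,5-trihydroxyphenoxy)phenoxy]phenoxy}-5-[2,6-dihydroxy-4-(2,4,6-trihydroxyphenoxy)phenoxy]benzene-1,2,3-triol | Oc1cc(O)c(Oc2cc(O)c(Oc3cc(O)c(O)c(O)c3Oc3cc(O)c(Oc4cc(O)c(Oc5cc(O)c(O)c(O)c5)c(O)c4)c(O)c3)c(O)c2)c(O)c1 | target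

## Step count and least certain steps

Total: 16 steps. Longest linear sequence: 16 steps, from 1 and 2 to 29; 6 and 11 enter as purchased inputs.

Step 8 (key step). What may go wrong: the ring opening may proceed with imperfect torquoselectivity, so that part of the material forms a ketene that cannot cyclise. The electron-rich para-silyloxyphenol 17 may also be oxidised, or lose its silyl group, during the heating or isolation. Fallback, from 13 back to 20: the free carbinol 13 would be heated instead (toluene, 110 °C), the longest-established form of this ring expansion. It should give the hydroquinone 5-[2,6-dimethoxy-4-(2,4,6-trimethoxyphenoxy)phenoxy]-2,3-dimethoxybenzene-1,4-diol F1. The two hydroxyls would then be told apart by sterics instead of by a silyl group. The C5 hydroxyl has a hydrogen neighbour, while the C2 hydroxyl lies between the aryloxy and a methoxy group. One equivalent of MeI with K2CO3 in acetone should therefore methylate C5 first and give 6-[2,6-dimethoxy-4-(2,4,6-trimethoxyphenoxy)phenoxy]-2,3,4-trimethoxyphenol F2. With 2 and Cs2CO3 in DMSO, F2 gives 20.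

Step 6. What may go wrong: vinyllithium 12 is an alpha-aryloxy carbenoid. It may fragment to aryloxide and acetylene, or transfer its charge to an arene C–H between two oxygens, before it meets 11; a second addition to the adduct is also possible. Fallback, from 7 back to 20: the weakly basic acetylide 8 (from 7 and n-BuLi as in step 4, not quenched) would be added to 11. This gives the alkynyl carbinol racemic 4-{[2,6-dimethoxy-4-(2,4,6-trimethoxyphenoxy)phenoxy]ethynyl}-4-hydroxy-2,3-dimethoxycyclobut-2-en-1-one F3. Heating F3 in toluene, the alkynyl variant of the same ring expansion (closure through a diradical, then hydrogen shift), should give the quinone 2-[2,6-dimethoxy-4-(2,4,6-trimethoxyphenoxy)phenoxy]-5,6-dimethoxycyclohexa-2,5-diene-1,4-dione F4. Reduction with Na2S2O4 gives the hydroquinone F1, and the selective methylation and substitution described for step 8 lead through F2 to 20. The costs are the lost C2/C5 differentiation and a possible diversion of the diradical to a five-membered ring.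

Step 5. What may go wrong: tin may be delivered partly to the terminal carbon, and the alpha-oxygenated vinylstannane may be protodestannylated on purification (base-washed silica or alumina would be used). Fallback, from 5 back to 10: phenol 5 would be O-vinylated with vinyl acetate, [Ir(cod)Cl]2 and Na2CO3 in toluene at 100 °C to give the vinyl ether 2-(ethenyloxy)-1,3-dimethoxy-5-(2,4,6-trimethoxyphenoxy)benzene F5. F5 would be deprotonated at the alpha position with t-BuLi in THF at −78 °C and quenched with Bu3SnCl to give 10. Ring metalation competes in this deprotonation, but the ring-stannylated isomers can be removed at this stage, before any squarate is committed.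

Step 10. What may go wrong: the C2 phenoxide 19 is flanked by an aryloxy and a methoxy group, so the substitution on the only moderately activated fluoride may be slower than decomposition of the phenoxide or of the aldehyde in hot DMSO. Fallback, from 18 back to 20: 18 would be desilylated with TBAF in THF to the free phenol 6-[2,6-dimethoxy-4-(2,4,6-trimethoxyphenoxy)phenoxy]-2,3,4-trimethoxyphenol F2. F2 would then be joined to purchased 4-bromo-2,6-dimethoxybenzaldehyde F6 by an Ullmann-type coupling (CuI, picolinic acid, K3PO4, DMSO, 90 °C), which depends less on the nucleophilicity of a hindered phenoxide, to give 20.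

Step 16. What may go wrong: cleavage of fourteen methyl ethers may stop short and leave partly methylated material that cannot be separated from the very polar product, and the free polyphenol may oxidise during work-up. Fallback, from 28 back to 29: the crude product of the BBr3 reaction would be acetylated (Ac2O, pyridine) to the pentadecaacetate of 29, F7, which can be purified on silica and separated from under-demethylated material. F7 would then be deacetylated under argon with catalytic NaOMe in degassed MeOH and neutralised with an acidic resin to release 29.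

## Further compounds

F1 | step 8 | 5-[2,6-dimethoxy-4-(2,4,6-trimethoxyphenoxy)phenoxy]-2,3-dimethoxybenzene-1,4-diol | COc1cc(OC)c(Oc2cc(OC)c(Oc3cc(O)c(OC)c(OC)c3O)c(OC)c2)c(OC)c1
F2 | step 8 | 6-[2,6-dimethoxy-4-(2,4,6-trimethoxyphenoxy)phenoxy]-2,3,4-trimethoxyphenol | COc1cc(OC)c(Oc2cc(OC)c(Oc3cc(OC)c(OC)c(OC)c3O)c(OC)c2)c(OC)c1
F3 | step 6 | racemic 4-{[2,6-dimethoxy-4-(2,4,6-trimethoxyphenoxy)phenoxy]ethynyl}-4-hydroxy-2,3-dimethoxycyclobut-2-en-1-one | COc1cc(OC)c(Oc2cc(OC)c(OC#CC3(O)C(OC)=C(OC)C3=O)c(OC)c2)c(OC)c1
F4 | step 6 | 2-[2,6-dimethoxy-4-(2,4,6-trimethoxyphenoxy)phenoxy]-5,6-dimethoxycyclohexa-2,5-diene-1,4-dione | COc1cc(OC)c(Oc2cc(OC)c(OC3=CC(=O)C(OC)=C(OC)C3=O)c(OC)c2)c(OC)c1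
F5 | step 5 | 2-(ethenyloxy)-1,3-dimethoxy-5-(2,4,6-trimethoxyphenoxy)benzene | COc1cc(OC)c(Oc2cc(OC)c(OC=C)c(OC)c2)c(OC)c1
F6 | step 10 | 4-bromo-2,6-dimethoxybenzaldehyde (purchased) | COc1cc(Br)cc(OC)c1C=O
F7 | step 16 | pentadecaacetate of 29 (every hydroxyl as its acetate) | CC(=O)Oc1cc(OC(C)=O)c(Oc2cc(OC(C)=O)c(Oc3cc(OC(C)=O)c(OC(C)=O)c(OC(C)=O)c3Oc3cc(OC(C)=O)c(Oc4cc(OC(C)=O)c(Oc5cc(OC(C)=O)c(OC(C)=O)c(OC(C)=O)c5)c(OC(C)=O)c4)c(OC(C)=O)c3)c(OC(C)=O)c2)c(OC(C)=O)c1
A1 | alternative 1 | methylated hexamer with free hydroxyls para to the ether oxygen on ring A, at C4 of ring C and at C4 of ring F | Oc1cc(OC)c(Oc2cc(OC)c(Oc3cc(OC)c(O)c(OC)c3Oc3cc(OC)c(Oc4cc(OC)c(Oc5cc(OC)c(O)c(OC)c5)c(OC)c4)c(OC)c3)c(OC)c2)c(OC)c1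
A2 | alternative 1 | methylated hexamer with formyl groups at the same three positions | O=Cc1cc(OC)c(Oc2cc(OC)c(Oc3cc(OC)c(C=O)c(OC)c3Oc3cc(OC)c(Oc4cc(OC)c(Oc5cc(OC)c(C=O)c(OC)c5)c(OC)c4)c(OC)c3)c(OC)c2)c(OC)c1
A3 | alternative 2 | dimethyl 2,4,6-trihydroxy-5-(methylated BCDEF aryloxy)benzene-1,3-dicarboxylate | COC(=O)c1c(O)c(C(=O)OC)c(O)c(Oc2cc(OC)c(Oc3cc(OC)c(OC)c(OC)c3Oc3cc(OC)c(Oc4cc(OC)c(Oc5cc(OC)c(OC)c(OC)c5)c(OC)c4)c(OC)c3)c(OC)c2)c1O
A4 | alternative 2 | dimethyl 3-oxopentanedioate | COC(=O)CC(=O)CC(=O)OC
A5 | alternative 2 | dimethyl 2-(methylated BCDEF aryloxy)propanedioate | COC(=O)C(Oc1cc(OC)c(Oc2cc(OC)c(OC)c(OC)c2Oc2cc(OC)c(Oc3cc(OC)c(Oc4cc(OC)c(OC)c(OC)c4)c(OC)c3)c(OC)c2)c(OC)c1)C(=O)OC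
A6 | alternative 3 | methylated ABC triaryl diether with iodine on C2 of ring C | COc1cc(OC)c(Oc2cc(OC)c(Oc3cc(OC)c(OC)c(OC)c3I)c(OC)c2)c(OC)c1
A7 | alternative 3 | 3,4,5-trimethoxy-2-(trimethylsilyl)phenyl trifluoromethanesulfonate | COc1cc(OS(=O)(=O)C(F)(F)F)c([Si](C)(C)C)c(OC)c1OC
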